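## Retrosynthetic overview

1. The target is 3β-acetoxy-9α-hydroxylabd-13-en-15,16-olide. The butenolide ring is bought as 4-bromofuran-2(5H)-one and attached last at C12–C13 (hydroboration/B-alkyl Suzuki coupling of a C9 vinyl carbinol). The 9α-OH comes from α-face epoxidation of a C9 exo-methylene and one-carbon homologation of the epoxide.
2. 3β-OAc and the C4 gem-dimethyl group come from a regiodefined C3 silyl enol ether (MeLi/MeI, NaBH4, Ac2O).
3. Rings A and B are formed together in one intramolecular Diels–Alder reaction of an acyclic trienone, through the bonds C1–C2 and C5–C10: ring A is the cyclohexene of the [4+2], ring B is the ring of the tether.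
4. Enabling feature: oxygen-bearing C9 is bonded to the quaternary C10 that carries C1, and oxygen-bearing C3 lies para to C10 in ring A. A C9 ketone therefore makes C10=C1 a methacryloyl dienophile, a C3 silyl enol ether makes C2=C3–C4=C5 a 2-silyloxydiene whose nucleophilic end C2 matches C1, and C6–C9 of ring B is the tether.
5. The trienone is made in six steps from hex-5-enoyl chloride. Its only stereocenter, C8, is set by auxiliary-controlled methylation and relays to C10 and C5 in the cycloaddition.

Key step: step 7

Remark on the chemistry: the SMILES is read as the trans-decalin with 3β-OAc, 5α-H, 8α-CH3 (8β-H), 9α-OH and 10β-CH3; labdane numbering is used throughout (ring A = C1–C5, C10; ring B = C5–C10); 3-(chloromethyl)furan, used only in a fallback, is taken as commercial.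

## Route

Step 1
Reactants: 1 (R)-4-benzyloxazolidin-2-one; 2 hex-5-enoyl chloride
Product: 4 (R)-4-benzyl-3-(hex-5-enoyl)oxazolidin-2-one, via lithium oxazolidinide 3 (not isolated)
Conditions: n-BuLi, THF, −78 °C; then 2, −78 → 0 °C
Reagents that add atoms: n-butyllithium, [Li]CCCC (lithium, in 3 only)
Why: N-acylation of the lithiated oxazolidinone by the acid chloride attaches the chiral auxiliary; no stereocenter is formed.

Step 2
Reactants: 4 (R)-4-benzyl-3-(hex-5-enoyl)oxazolidin-2-one
Product: 6 (R)-4-benzyl-3-[(R)-2-methylhex-5-enoyl]oxazolidin-2-one, via sodium enolate 5 (not isolated)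
Conditions: NaN(SiMe3)2, THF, −78 °C; then MeI, −78 → −40 °C
Reagents that add atoms: iodomethane, CI; sodium bis(trimethylsilyl)amide, C[Si](C)(C)N([Na])[Si](C)(C)C (sodium, in 5 only)
Why: Evans asymmetric alkylation; the chelated (Z)-enolate is methylated on the face opposite the benzyl group, which should set the future C8 as (R).

Step 3
Reactants: 6 (R)-4-benzyl-3-[(R)-2-methylhex-5-enoyl]oxazolidin-2-one
Product: 7 (R)-N-methoxy-N,2-dimethylhex-5-enamide
Conditions: MeNHOMe·HCl, AlMe3, CH2Cl2, −10 °C → rt
Reagents that add atoms: N,O-dimethylhydroxylamine hydrochloride, CNOC.Cl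
Why: Weinreb transamination by the aluminium amide cleaves the exocyclic imide carbonyl without epimerising the α-stereocenter and returns the auxiliary.

Step 4
Reactants: 7 (R)-N-methoxy-N,2-dimethylhex-5-enamide; 8 3-(triphenyl-λ5-phosphanylidene)butan-2-one
Product: 10 (2R,5E)-N-methoxy-N,2,6-trimethyl-7-oxooct-5-enamide, via aldehyde 9 (not isolated)
Conditions: O3, CH2Cl2, −78 °C; PPh3, → rt; evaporate; then 8, PhMe, 80 °C
Reagents that add atoms: ozone, [O-][O+]=O
Why: ozonolysis of the only alkene followed by Wittig olefination with the stabilised, α-branched ylide should give the (E)-trisubstituted enone under thermodynamic control; the amide and C8 are untouched.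

Step 5
Reactants: 10 (2R,5E)-N-methoxy-N,2,6-trimethyl-7-oxooct-5-enamide
Product: 11 (2R,5E)-N-methoxy-N,2,6-trimethyl-7-[(triethylsilyl)oxy]octa-5,7-dienamide
Conditions: Et3SiOTf, Et3N, CH2Cl2, −78 → 0 °C
Reagents that add atoms: triethylsilyl trifluoromethanesulfonate, CC[Si](CC)(CC)OS(=O)(=O)C(F)(F)F
Why: soft enolisation of the methyl enone at its α′-methyl gives the cross-conjugated 2-silyloxy-1,3-diene; the amide α-hydrogen is far less acidic and is not touched.

Step 6
Reactants: 11 (2R,5E)-N-methoxy-N,2,6-trimethyl-7-[(triethylsilyl)oxy]octa-5,7-dienamide; 12 isopropenylmagnesium bromide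
Product: 13 (4R,7E)-2,4,8-trimethyl-9-[(triethylsilyl)oxy]deca-1,7,9-trien-3-one
Conditions: THF, −20 → 0 °C; cold aq. NH4Cl; used crude
Reagents that add atoms: none
Why: Weinreb ketone synthesis; the chelated tetrahedral adduct survives until the quench, so one isopropenyl group adds and C8 is not epimerised, and silyl enol ethers tolerate Grignard reagents.

Step 7
Reactants: 13 (4R,7E)-2,4,8-trimethyl-9-[(triethylsilyl)oxy]deca-1,7,9-trien-3-one
Product: 14 (2R,4aS,8aS)-2,5,8a-trimethyl-6-[(triethylsilyl)oxy]-3,4,4a,7,8,8a-hexahydronaphthalen-1(2H)-one (labdane numbering: C3 silyl enol ether with C3=C4, 9-ketone, 5α-H, 8α-CH3, 10β-CH3, trans-fused)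
Conditions: PhMe (0.02 M), BHT (cat.), 90 °C
Reagents that add atoms: none
Why: Thermal, concerted but asynchronous intramolecular [4+2] cycloaddition (type 1 intramolecular Diels–Alder reaction), in which the nucleophilic diene terminus C2 bonds to the enone β-carbon C1 ahead of the C5–C10 bond. The closest known reaction type is the cyclisation of 1,7,9-decatrien-3-ones (dienophile carbonyl inside the tether) to 1-decalones, including 2-methyl trienones that give angular methyl groups and 2-silyloxydiene substrates. Ring A closes as the cyclohexene of the [4+2] (bonds C1–C2 and C5–C10), and ring B closes in the fused mode as the six-membered ring of the four-atom tether C6–C9, through the same C5–C10 bond. C10 is controlled by the C8 stereocenter: in both possible transition states the C10 methyl is axial on the forming ring B, so the C8 methyl must sit equatorial in a chair-like tether to avoid a syn-diaxial methyl/methyl contact, and this fixes the dienophile face. C5 is controlled by the exo orientation of the tether carbonyl (dienophile methyl under the diene), which keeps the diene carbon C4 equatorial on ring B and should give the trans ring fusion. Regiochemistry is fixed by the tether and reinforced by the para-directing silyloxy group; the step needs tether-exo over tether-endo selectivity, for which the α-methyl of the dienophile and the axial penalty for C4 in the endo mode are relied on, and the (E)-C4=C5 geometry keeps the tether outside the s-cis diene.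

Step 8
Reactants: 14 trans-fused octalone (as named in step 7)
Product: 15 9-methylene analogue of 14 (C9=CH2 in place of C9=O; C3 triethylsilyl enol ether, 5α-H, 8α-CH3, 10β-CH3)
Conditions: Cp2TiMe2, PhMe/THF, 70 °C, dark
Reagents that add atoms: dimethyltitanocene (Cp2TiMe2), C[Ti](C)(C1C=CC=C1)C1C=CC=C1
Why: Petasis methylenation through Cp2Ti=CH2 converts hindered, enolisable ketones into methylene compounds without base, so the silyl enol ether and the equatorial C8 methyl should be kept.

Step 9
Reactants: 15 9-methylene silyl enol ether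
Product: 17 12,13,14,15,16-pentanorlabd-9(11)-en-3-one (4,4,8α,10β-tetramethyl-9-methylene-5α-decalin-3-one), via lithium enolate 16 (not isolated)
Conditions: MeLi, THF, 0 °C → rt; then MeI, DMPU, −78 → 0 °C
Reagents that add atoms: iodomethane, CI; methyllithium, [Li]C (lithium, in 16 only)
Why: MeLi cleaves the silyl enol ether to the regiodefined C3–C4 lithium enolate, which is C-methylated at C4 to complete the gem-dimethyl group; no stereocenter is formed.

Step 10
Reactants: 17 12,13,14,15,16-pentanorlabd-9(11)-en-3-one
Product: 18 12,13,14,15,16-pentanorlabd-9(11)-en-3β-ol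
Conditions: NaBH4, MeOH/THF, 0 °C
Reagents that add atoms: none
Why: hydride reduction of a 4,4-dimethyl-3-ketone in a trans-decalin delivers hydride axially from the α face, which should give the equatorial 3β-alcohol.

Step 11
Reactants: 18 12,13,14,15,16-pentanorlabd-9(11)-en-3β-ol
Product: 19 9α,11-epoxy-12,13,14,15,16-pentanorlabdan-3β-ol (spiro-oxirane at C9, oxygen α and axial, C11 β)
Conditions: mCPBA, NaHCO3, CH2Cl2, 0 °C
Reagents that add atoms: 3-chloroperoxybenzoic acid, OOC(=O)c1cccc(Cl)c1
Why: Prilezhaev epoxidation of the exocyclic alkene should occur on the α face, away from the axial C10 methyl on the adjacent carbon, placing the oxygen axial (9α) and C11 equatorial.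

Step 12
Reactants: 19 9α,11-epoxy-12,13,14,15,16-pentanorlabdan-3β-ol
Product: 20 13,14,15,16-tetranorlabd-11-ene-3β,9α-diol (β-vinyl group on C9)
Conditions: Me3SI, n-BuLi (excess), THF, −10 °C → rt
Reagents that add atoms: trimethylsulfonium iodide, C[S+](C)C.[I-]
Why: one-carbon homologation of an epoxide to an allylic alcohol with excess dimethylsulfonium methylide (SN2 opening at the CH2 carbon C11, then ylide-mediated loss of Me2S); the C9–O bond is not touched, so the 9α configuration is retained.

Step 13
Reactants: 20 13,14,15,16-tetranorlabd-11-ene-3β,9α-diol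
Product: 21 3β-acetoxy-13,14,15,16-tetranorlabd-11-en-9α-ol
Conditions: Ac2O, pyridine, DMAP (cat.), CH2Cl2, rt
Reagents that add atoms: acetic anhydride, CC(=O)OC(C)=O
Why: acylation of the secondary equatorial 3β-OH; the tertiary 9-OH, flanked by C8 and the quaternary C10, should not acylate under these conditions.

Step 14
Reactants: 21 3β-acetoxy-13,14,15,16-tetranorlabd-11-en-9α-ol; 22 4-bromofuran-2(5H)-one
Product: 24 3β-acetoxy-9α-hydroxylabd-13-en-15,16-olide (target), via B-alkyl-9-BBN adduct 23 (not isolated)
Conditions: 9-BBN, THF, rt → 50 °C; then 22, PdCl2(dppf) (cat.), AsPh3, aq. K3PO4, DMF, rt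
Reagents that add atoms: 9-borabicyclo[3.3.1]nonane, B1C2CCCC1CCC2 (boron and its ring, in 23 only)
Why: anti-Markovnikov hydroboration places boron on C12, and B-alkyl Suzuki–Miyaura coupling with the β-bromo butenolide forms C12–C13; the acetate and the tertiary alcohol are tolerated and no stereocenter is formed.

## Compound list

1 | (R)-4-benzyloxazolidin-2-one | O=C1N[C@H](Cc2ccccc2)CO1 | starting material
2 | hex-5-enoyl chloride | C=CCCCC(Cl)=O | starting material
3 | lithium (R)-4-benzyl-2-oxooxazolidin-3-ide (not isolated) | [Li]N1[C@H](Cc2ccccc2)COC1=O | intermediate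
4 | (R)-4-benzyl-3-(hex-5-enoyl)oxazolidin-2-one | C=CCCCC(=O)N1[C@H](Cc2ccccc2)COC1=O | intermediate
5 | sodium (Z)-enolate of 4 (not isolated) | C=CCC/C=C(\O[Na])N1[C@H](Cc2ccccc2)COC1=O | intermediate
6 | (R)-4-benzyl-3-[(R)-2-methylhex-5-enoyl]oxazolidin-2-one | C=CCC[C@@H](C)C(=O)N1[C@H](Cc2ccccc2)COC1=O | intermediate
7 | (R)-N-methoxy-N,2-dimethylhex-5-enamide | C=CCC[C@@H](C)C(=O)N(C)OC | intermediate
8 | 3-(triphenyl-λ5-phosphanylidene)butan-2-one | CC(=O)C(C)=P(c1ccccc1)(c1ccccc1)c1ccccc1 | starting material
9 | (R)-N-methoxy-N,2-dimethyl-5-oxopentanamide (not isolated) | O=CCC[C@@H](C)C(=O)N(C)OC | intermediate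
10 | (2R,5E)-N-methoxy-N,2,6-trimethyl-7-oxooct-5-enamide | CC(=O)/C(C)=C/CC[C@@H](C)C(=O)N(C)OC | intermediate
11 | (2R,5E)-N-methoxy-N,2,6-trimethyl-7-[(triethylsilyl)oxy]octa-5,7-dienamide | C=C(O[Si](CC)(CC)CC)/C(C)=C/CC[C@@H](C)C(=O)N(C)OC | intermediate
12 | isopropenylmagnesium bromide (prop-1-en-2-ylmagnesium bromide) | C=C(C)[Mg]Br | starting material
13 | (4R,7E)-2,4,8-trimethyl-9-[(triethylsilyl)oxy]deca-1,7,9-trien-3-one | C=C(C)C(=O)[C@H](C)CC/C=C(\C)C(=C)O[Si](CC)(CC)CC | intermediate
14 | (2R,4aS,8aS)-2,5,8a-trimethyl-6-[(triethylsilyl)oxy]-3,4,4a,7,8,8a-hexahydronaphthalen-1(2H)-one (trans-fused; 5α-H, 8α-CH3, 10β-CH3) | CC[Si](CC)(CC)OC=1CC[C@@]2(C)[C@@H](CC[C@@H](C)C2=O)C=1C | intermediate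
15 | 9-methylene analogue of 14 (C3 triethylsilyl enol ether, C9=CH2, 5α-H, 8α-CH3, 10β-CH3) | CC[Si](CC)(CC)OC=1CC[C@@]2(C)[C@@H](CC[C@@H](C)C2=C)C=1C | intermediate
16 | lithium C3–C4 enolate from 15 (not isolated) | [Li]OC=1CC[C@@]2(C)[C@@H](CC[C@@H](C)C2=C)C=1C | intermediate
17 | 12,13,14,15,16-pentanorlabd-9(11)-en-3-one (5α-H, 8α-CH3, 10β-CH3) | O=C1CC[C@@]2(C)[C@@H](CC[C@@H](C)C2=C)C1(C)C | intermediate
18 | 12,13,14,15,16-pentanorlabd-9(11)-en-3β-ol | O[C@H]1CC[C@@]2(C)[C@@H](CC[C@@H](C)C2=C)C1(C)C | intermediate
19 | 9α,11-epoxy-12,13,14,15,16-pentanorlabdan-3β-ol | O[C@H]1CC[C@@]2(C)[C@@H](CC[C@@H](C)[C@]23CO3)C1(C)C | intermediate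
20 | 13,14,15,16-tetranorlabd-11-ene-3β,9α-diol | O[C@H]1CC[C@@]2(C)[C@@H](CC[C@@H](C)[C@]2(O)C=C)C1(C)C | intermediate
21 | 3β-acetoxy-13,14,15,16-tetranorlabd-11-en-9α-ol | CC(=O)O[C@H]1CC[C@@]2(C)[C@@H](CC[C@@H](C)[C@]2(O)C=C)C1(C)C | intermediate
22 | 4-bromofuran-2(5H)-one | O=C1C=C(Br)CO1 | starting material
23 | 3β-acetoxy-12-(9-borabicyclo[3.3.1]nonan-9-yl)-13,14,15,16-tetranorlabdan-9α-ol (not isolated) | CC(=O)O[C@H]1CC[C@@]2(C)[C@@H](CC[C@@H](C)[C@]2(O)CCB2C3CCCC2CCC3)C1(C)C | intermediate
24 | 3β-acetoxy-9α-hydroxylabd-13-en-15,16-olide (CNP0578261.2) | CC(=O)O[C@H]1CC[C@@]2(C)[C@@H](CC[C@@H](C)[C@]2(O)CCC2=CC(=O)OC2)C1(C)C | target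

## Step count and risks

Total step count: 14. Longest linear sequence: 14 steps (2 → 24).

Steps most likely to fail:

**Step 7 (cycloaddition).** What may go wrong: competition from the tether-endo transition state, giving poor control of the ring fusion at C5. Fallback (sets out from 13, returns at 17): the cycloaddition is run as before and the mixture of 14 and its cis-fused C5 epimer F1 is not separated. Methylenation with Cp2TiMe2 as in step 8 gives 15 together with the C5-epimeric methylene compound F2. Saegusa–Ito dehydrogenation (Pd(OAc)2, MeCN, rt) converts both epimers into one compound, the 4-methyl-3-keto-4-ene F3, in which C5 is no longer a stereocenter. Birch-type reductive methylation (Li, NH3/THF, t-BuOH, −78 °C; then MeI) protonates C5 axially, trans to the C10 methyl, and methylates the resulting C3–C4 enolate at C4, which gives 17. In this variant the cycloaddition only has to set C10 against C8, which both transition states do in the same sense.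

**Step 12 (epoxide homologation).** What may go wrong: decomposition of the thermally labile ylide before it opens the hindered, neopentyl-type epoxide carbon C11. Fallback (sets out from 19, returns at 24, bypassing 20–23): 3-(chloromethyl)furan and Mg in THF give (furan-3-ylmethyl)magnesium chloride F4, a stable carbon nucleophile that already carries the lactone carbons. It opens 19 at C11 (CuI cat., THF, −20 °C → rt) to the furyl diol F5. Acetylation as in step 13 gives the furyl 3-acetate F6. Dye-sensitised photooxygenation (O2, rose bengal, hν, i-Pr2NEt, CH2Cl2, −78 °C) gives the γ-hydroxybutenolide F7, with the carbonyl on the side remote from the alkyl chain because the hindered base removes the less hindered bridgehead hydrogen of the endoperoxide. NaBH4 (EtOH, 0 °C; mild acid work-up) reduces the masked aldehyde and relactonises to 24.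

**Step 14 (hydroboration/coupling).** What may go wrong: incomplete hydroboration of the vinyl group next to the fully substituted C9, or base-induced degradation of the bromobutenolide before transmetalation. Fallback (sets out from 21, returns at 24): Heck coupling of 21 with 22 under ligand-free phase-transfer conditions (Pd(OAc)2, n-Bu4NCl, NaHCO3, DMF, 60 °C) gives the (E)-dienolide F8; the tertiary carbinol carbon has no hydrogen, so β-hydride elimination can only give the diene. Chemoselective hydrogenation of the disubstituted C11=C12 bond (H2, RhCl(PPh3)3, benzene/EtOH), which should leave the trisubstituted conjugated butenolide alkene, gives 24.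

## Further compounds

F1 | step 7 | cis-fused C5 epimer of 14 (5β-H) | CC[Si](CC)(CC)OC=1CC[C@@]2(C)[C@H](CC[C@@H](C)C2=O)C=1C
F2 | step 7 | cis-fused C5 epimer of 15 (5β-H, C9=CH2) | CC[Si](CC)(CC)OC=1CC[C@@]2(C)[C@H](CC[C@@H](C)C2=C)C=1C
F3 | step 7 | 4,8α,10β-trimethyl-9-methylene-octal-4-en-3-one (labdane numbering; C4=C5 enone) | O=C1CC[C@@]2(C)C(CC[C@@H](C)C2=C)=C1C
F4 | step 12 | (furan-3-ylmethyl)magnesium chloride | Cl[Mg]Cc1ccoc1
F5 | step 12 | 15,16-epoxylabda-13(16),14-diene-3β,9α-diol (furyl diol) | O[C@H]1CC[C@@]2(C)[C@@H](CC[C@@H](C)[C@]2(O)CCc2ccoc2)C1(C)C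
F6 | step 12 | 3β-acetoxy-15,16-epoxylabda-13(16),14-dien-9α-ol (furyl acetate) | CC(=O)O[C@H]1CC[C@@]2(C)[C@@H](CC[C@@H](C)[C@]2(O)CCc2ccoc2)C1(C)C
F7 | step 12 | 3β-acetoxy-9α,16-dihydroxylabd-13-en-15,16-olide (γ-hydroxybutenolide, C16 epimers) | CC(=O)O[C@H]1CC[C@@]2(C)[C@@H](CC[C@@H](C)[C@]2(O)CCC2=CC(=O)OC2O)C1(C)C
F8 | step 14 | (11E)-3β-acetoxy-9α-hydroxylabda-11,13-dien-15,16-olide | CC(=O)O[C@H]1CC[C@@]2(C)[C@@H](CC[C@@H](C)[C@]2(O)/C=C/C2=CC(=O)OC2)C1(C)C
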